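**Retrosynthetic overview**
1. Target 15 ⇐ 14: global hydrogenolysis of six benzyl ethers under neutral conditions (last step).
2. 14 ⇐ 11 (through phenol 12): key disconnection at C2–O1 of the chromanone ring C, an enantioselective 6-endo oxa-Michael closure of an α-aryl-2'-hydroxychalcone; C2 is set in the C–O bond formation and C3 follows thermodynamically (trans).
3. 11 ⇐ 9 + 10: aldol condensation of a deoxybenzoin with 4-(benzyloxy)benzaldehyde.
4. 9 ⇐ 3 + 8: Pd-catalysed ketone α-arylation joins the ring A ketone to the bromoflavone (the C3–C3' inter-flavonoid bond).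
5. 8 ⇐ 6 ⇐ 2 + 5: the flavone pyranone ring is made first by oxidative C–O cyclisation of a chalcone; both ring A units come from 2',4',6'-trihydroxyacetophenone, and the chromanone ring is formed last.

Assumption: the drawn (2R,3S) configuration is the trans (diequatorial) 2,3-diaryl arrangement, which I checked from the SMILES and which is the thermodynamically preferred one.

**Route**

Step 1
Reactants: 1 1-(2,4,6-trihydroxyphenyl)ethan-1-one
Product: 2 1-[2,4-bis(benzyloxy)-6-hydroxyphenyl]ethan-1-one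
Conditions: BnBr (2.1 equiv), K2CO3, DMF, 70 °C
Reagents that add atoms: benzyl bromide, BrCc1ccccc1
Why: Williamson etherification in which the one ortho-OH that stays hydrogen-bonded to the acetyl carbonyl is the least nucleophilic, so two equivalents of benzyl bromide cap the other ortho-OH and the para-OH and leave the chelated phenol free.

Step 2
Reactants: 2 1-[2,4-bis(benzyloxy)-6-hydroxyphenyl]ethan-1-one
Product: 3 1-[2,4-bis(benzyloxy)-6-(methoxymethoxy)phenyl]ethan-1-one
Conditions: NaH (1.2 equiv), MOMCl, DMF, 0 °C to rt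
Reagents that add atoms: chloromethyl methyl ether, COCCl
Why: Williamson etherification of the chelated phenol after irreversible deprotonation with NaH, giving a MOM ether that is orthogonal to benzyl, survives strong base and palladium, and can later be removed by mild acid.

Step 3
Reactants: 4 3-bromo-4-hydroxybenzaldehyde
Product: 5 4-(benzyloxy)-3-bromobenzaldehyde
Conditions: BnBr (1.1 equiv), K2CO3, DMF, rt
Reagents that add atoms: benzyl bromide, BrCc1ccccc1
Why: Williamson etherification of an acidic para-formyl phenol, which is clean because the aldehyde has no enolisable position.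

Step 4
Reactants: 2 1-[2,4-bis(benzyloxy)-6-hydroxyphenyl]ethan-1-one; 5 4-(benzyloxy)-3-bromobenzaldehyde
Product: 6 (E)-1-[2,4-bis(benzyloxy)-6-hydroxyphenyl]-3-[4-(benzyloxy)-3-bromophenyl]prop-2-en-1-one
Conditions: KOH (50% aq), EtOH/THF, rt; then dilute HCl at 0 °C
Reagents that add atoms: none
Why: Claisen–Schmidt aldol condensation between the only enolisable partner (the acetyl group) and a non-enolisable aldehyde, with E1cB dehydration giving the E-chalcone while the aryl bromide and benzyl ethers are inert to aqueous KOH.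

Step 5
Reactants: 6 (E)-1-[2,4-bis(benzyloxy)-6-hydroxyphenyl]-3-[4-(benzyloxy)-3-bromophenyl]prop-2-en-1-one
Product: 8 5,7-bis(benzyloxy)-2-[4-(benzyloxy)-3-bromophenyl]-4H-chromen-4-one, via racemic flavanone 7 (not isolated)
Conditions: I2 (10 mol%), DMSO, 130 °C
Reagents that add atoms: none
Why: iodine-catalysed oxidative cyclisation of a 2'-hydroxychalcone, in which ring closure to flavanone 7 is followed by iodine-mediated dehydrogenation with DMSO as the terminal oxidant, a standard flavone synthesis that tolerates benzyl ethers and aryl bromides.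

Step 6
Reactants: 3 1-[2,4-bis(benzyloxy)-6-(methoxymethoxy)phenyl]ethan-1-one; 8 5,7-bis(benzyloxy)-2-[4-(benzyloxy)-3-bromophenyl]-4H-chromen-4-one
Product: 9 1-[2,4-bis(benzyloxy)-6-(methoxymethoxy)phenyl]-2-{2-(benzyloxy)-5-[5,7-bis(benzyloxy)-4-oxo-4H-chromen-2-yl]phenyl}ethan-1-one
Conditions: Pd2(dba)3 (2.5 mol%), XPhos (6 mol%), NaOtBu (2.2 equiv), toluene, 80 °C (3 in 1.3-fold excess)
Reagents that add atoms: none
Why: Buchwald–Hartwig-type ketone α-arylation in which the sodium enolate of methyl ketone 3 couples with the aryl bromide after its oxidative addition to zerovalent palladium, the bulky biaryl phosphine favouring reductive elimination at the ortho-alkoxy aryl group and monoarylation, with no free phenol or other acidic C–H present.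

Step 7
Reactants: 9 1-[2,4-bis(benzyloxy)-6-(methoxymethoxy)phenyl]-2-{2-(benzyloxy)-5-[5,7-bis(benzyloxy)-4-oxo-4H-chromen-2-yl]phenyl}ethan-1-one; 10 4-(benzyloxy)benzaldehyde
Product: 11 (E)-1-[2,4-bis(benzyloxy)-6-(methoxymethoxy)phenyl]-2-{2-(benzyloxy)-5-[5,7-bis(benzyloxy)-4-oxo-4H-chromen-2-yl]phenyl}-3-[4-(benzyloxy)phenyl]prop-2-en-1-one
Conditions: piperidine (0.3 equiv), AcOH (0.3 equiv), toluene, Dean–Stark, reflux
Reagents that add atoms: none
Why: Knoevenagel-type aldol condensation of the acidic benzylic CH2 of the deoxybenzoin with the piperidinium-activated, non-enolisable aldehyde under azeotropic water removal, giving the thermodynamic E-alkene (aroyl trans to the β-aryl), while the MOM ether on the ortho oxygen makes premature ring closure impossible.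

Step 8
Reactants: 11 (E)-1-[2,4-bis(benzyloxy)-6-(methoxymethoxy)phenyl]-2-{2-(benzyloxy)-5-[5,7-bis(benzyloxy)-4-oxo-4H-chromen-2-yl]phenyl}-3-[4-(benzyloxy)phenyl]prop-2-en-1-one
Product: 14 (2R,3S)-5,7-bis(benzyloxy)-3-{2-(benzyloxy)-5-[5,7-bis(benzyloxy)-4-oxo-4H-chromen-2-yl]phenyl}-2-[4-(benzyloxy)phenyl]chroman-4-one, via free phenol chalcone 12 (not isolated), via chromenol 13 (not isolated)
Conditions: NaHSO4·SiO2, CH2Cl2, rt, 1–2 h; filter, swap to toluene; then squaramide from 9-amino-9-deoxy-epi-quinidine or 9-amino-9-deoxy-epi-quinine and 3,5-bis(trifluoromethyl)aniline (10 mol%, whichever pseudoenantiomer leads to (2R,3S)-14), toluene, −20 to 0 °C; cold filtration through silica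
Reagents that add atoms: none
Why: Proposed new method: the solid acid removes only the phenolic MOM ether and unveils the hydrogen-bonded 2'-phenol of 12 with no base present, after which the bifunctional catalyst deprotonates that phenol with its quinuclidine nitrogen while its squaramide N–H bonds hold the enone carbonyl, so the chiral ammonium phenoxide adds 6-endo to one face of the β-carbon and forms the C2–O1 bond enantioselectively to give enol 13, whose ketonisation under the same amine is thermodynamically controlled and places the C3 aryl trans (diequatorial) to the C2 aryl to give (2R,3S); the closest known reaction is the cinchona thiourea-catalysed oxa-Michael cyclisation of 2'-hydroxychalcones activated by an α-ester group to flavanones, which has not been shown for an α-aryl chalcone that lacks such activation and creates two adjacent stereocentres.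

Step 9
Reactants: 14 (2R,3S)-5,7-bis(benzyloxy)-3-{2-(benzyloxy)-5-[5,7-bis(benzyloxy)-4-oxo-4H-chromen-2-yl]phenyl}-2-[4-(benzyloxy)phenyl]chroman-4-one
Product: 15 (2R,3S)-3-[5-(5,7-dihydroxy-4-oxo-4H-chromen-2-yl)-2-hydroxyphenyl]-5,7-dihydroxy-2-(4-hydroxyphenyl)-2,3-dihydro-4H-chromen-4-one (CNP0324936.1)
Conditions: H2 (1 atm), Pd/C (10 wt%), THF/MeOH (1:1), rt
Reagents that add atoms: none
Why: heterogeneous catalytic hydrogenolysis of six aryl benzyl ethers under neutral conditions, where the ketones, the flavone C2=C3 bond and the benzylic C2–O1 bond react much more slowly at 1 atm, and where the absence of acid or base avoids ring-opening epimerisation at C2 and cyclodehydration of the freed 2-hydroxyphenyl group onto the C4 ketone, so neither stereocentre is touched.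

**Compound list**
1 | 1-(2,4,6-trihydroxyphenyl)ethan-1-one (2',4',6'-trihydroxyacetophenone) | CC(=O)c1c(O)cc(O)cc1O | starting material
2 | 1-[2,4-bis(benzyloxy)-6-hydroxyphenyl]ethan-1-one | CC(=O)c1c(O)cc(OCc2ccccc2)cc1OCc1ccccc1 | intermediate
3 | 1-[2,4-bis(benzyloxy)-6-(methoxymethoxy)phenyl]ethan-1-one | CC(=O)c1c(OCOC)cc(OCc2ccccc2)cc1OCc1ccccc1 | intermediate
4 | 3-bromo-4-hydroxybenzaldehyde | O=Cc1ccc(O)c(Br)c1 | starting material
5 | 4-(benzyloxy)-3-bromobenzaldehyde | O=Cc1ccc(OCc2ccccc2)c(Br)c1 | intermediate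
6 | (E)-1-[2,4-bis(benzyloxy)-6-hydroxyphenyl]-3-[4-(benzyloxy)-3-bromophenyl]prop-2-en-1-one | O=C(/C=C/c1ccc(OCc2ccccc2)c(Br)c1)c1c(O)cc(OCc2ccccc2)cc1OCc1ccccc1 | intermediate
7 | 5,7-bis(benzyloxy)-2-[4-(benzyloxy)-3-bromophenyl]chroman-4-one (racemic; formed in the flask, not isolated) | O=C1CC(c2ccc(OCc3ccccc3)c(Br)c2)Oc2cc(OCc3ccccc3)cc(OCc3ccccc3)c12 | intermediate
8 | 5,7-bis(benzyloxy)-2-[4-(benzyloxy)-3-bromophenyl]-4H-chromen-4-one | O=c1cc(-c2ccc(OCc3ccccc3)c(Br)c2)oc2cc(OCc3ccccc3)cc(OCc3ccccc3)c12 | intermediate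
9 | 1-[2,4-bis(benzyloxy)-6-(methoxymethoxy)phenyl]-2-{2-(benzyloxy)-5-[5,7-bis(benzyloxy)-4-oxo-4H-chromen-2-yl]phenyl}ethan-1-one | O=C(Cc1cc(-c2cc(=O)c3c(OCc4ccccc4)cc(OCc4ccccc4)cc3o2)ccc1OCc1ccccc1)c1c(OCOC)cc(OCc2ccccc2)cc1OCc1ccccc1 | intermediate
10 | 4-(benzyloxy)benzaldehyde | O=Cc1ccc(OCc2ccccc2)cc1 | starting material
11 | (E)-1-[2,4-bis(benzyloxy)-6-(methoxymethoxy)phenyl]-2-{2-(benzyloxy)-5-[5,7-bis(benzyloxy)-4-oxo-4H-chromen-2-yl]phenyl}-3-[4-(benzyloxy)phenyl]prop-2-en-1-one | O=C(/C(=C/c1ccc(OCc2ccccc2)cc1)c1cc(-c2cc(=O)c3c(OCc4ccccc4)cc(OCc4ccccc4)cc3o2)ccc1OCc1ccccc1)c1c(OCOC)cc(OCc2ccccc2)cc1OCc1ccccc1 | intermediate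
12 | (E)-1-[2,4-bis(benzyloxy)-6-hydroxyphenyl]-2-{2-(benzyloxy)-5-[5,7-bis(benzyloxy)-4-oxo-4H-chromen-2-yl]phenyl}-3-[4-(benzyloxy)phenyl]prop-2-en-1-one (formed in the flask, not isolated) | O=C(/C(=C/c1ccc(OCc2ccccc2)cc1)c1cc(-c2cc(=O)c3c(OCc4ccccc4)cc(OCc4ccccc4)cc3o2)ccc1OCc1ccccc1)c1c(O)cc(OCc2ccccc2)cc1OCc1ccccc1 | intermediate
13 | (2S)-5,7-bis(benzyloxy)-3-{2-(benzyloxy)-5-[5,7-bis(benzyloxy)-4-oxo-4H-chromen-2-yl]phenyl}-2-[4-(benzyloxy)phenyl]-2H-chromen-4-ol (enol, not isolated; same spatial arrangement at C2 as in 14, the descriptor reads S only because C3 is sp2 here) | OC1=C(c2cc(-c3cc(=O)c4c(OCc5ccccc5)cc(OCc5ccccc5)cc4o3)ccc2OCc2ccccc2)[C@H](c2ccc(OCc3ccccc3)cc2)Oc2cc(OCc3ccccc3)cc(OCc3ccccc3)c12 | intermediate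
14 | (2R,3S)-5,7-bis(benzyloxy)-3-{2-(benzyloxy)-5-[5,7-bis(benzyloxy)-4-oxo-4H-chromen-2-yl]phenyl}-2-[4-(benzyloxy)phenyl]chroman-4-one (trans) | O=C1c2c(OCc3ccccc3)cc(OCc3ccccc3)cc2O[C@@H](c2ccc(OCc3ccccc3)cc2)[C@@H]1c1cc(-c2cc(=O)c3c(OCc4ccccc4)cc(OCc4ccccc4)cc3o2)ccc1OCc1ccccc1 | intermediate
15 | (2R,3S)-3-[5-(5,7-dihydroxy-4-oxo-4H-chromen-2-yl)-2-hydroxyphenyl]-5,7-dihydroxy-2-(4-hydroxyphenyl)-2,3-dihydro-4H-chromen-4-one (CNP0324936.1) | O=C1c2c(O)cc(O)cc2O[C@@H](c2ccc(O)cc2)[C@@H]1c1cc(-c2cc(=O)c3c(O)cc(O)cc3o2)ccc1O | target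

**Step count and risks**

Total steps: 9. Longest linear sequence: 7 (step 1 or step 3, then steps 4, 5, 6, 7, 8, 9).

Most likely to fail, in order:

Step 8 (the proposed new method). Three things can go wrong:
- The unactivated, hindered α-aryl enone may close slowly.
- Enantiomeric excess can be lost through uncatalysed closure of 12 or through retro-oxa-Michael opening of 14 while the amine is present; hence the low temperature, the immediate use of 12 and the cold silica filtration.
- The sense of induction is not known in advance. It must be assigned on the first run, and the pseudoenantiomer of the catalyst that delivers 14 is the one used.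

Fallback with known chemistry, setting out from 11 and coming back at 14: cleave the MOM ether with NaHSO4·SiO2 as before to give phenol 12, then close the ring with catalytic piperidine in EtOH at reflux, the classical amine-mediated route to trans-2,3-diarylchromanones. This gives the racemate, that is 14 together with its mirror image, the (2S,3R)-hexabenzyl chromanone F7. Separate the two on a preparative chiral SFC column (amylose tris(3,5-dimethylphenylcarbamate) phase). F7 is returned to the piperidine conditions, where ring opening and re-closure racemise C2, and is recycled.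

Step 6 (α-arylation). The enolate is flanked by two ortho substituents, the aryl bromide carries an ortho benzyloxy group, and tert-butoxide could attack the flavone.

Fallback, setting out from 2 and 8 and coming back at 9: heat 2 with N,N-dimethylformamide dimethyl acetal to give the (E)-enaminone F1. Treat it with I2 in CHCl3 to close and iodinate it to 5,7-bis(benzyloxy)-3-iodochromone F2. Convert 8 with B2pin2, Pd(dppf)Cl2 and KOAc in dioxane at 90 °C into the flavone pinacol boronate F3. Join F2 and F3 by Suzuki coupling (Pd(PPh3)4, aqueous K2CO3, dioxane, 80 °C) to give the isoflavone–flavone F4. Open the isoflavone ring with aqueous KOH in EtOH at reflux, the classical degradation of isoflavones to deoxybenzoins with loss of formate, to give the 2'-hydroxydeoxybenzoin F5. Cap its phenol with NaH and MOMCl in DMF to reach 9.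

Step 7 (condensation). The deoxybenzoin is very hindered, the reaction may stall, and E/Z mixtures would lower the selectivity of step 8.

Fallback, setting out from 9 (with 10) and coming back at 11: deprotonate 9 with LiN(SiMe3)2 in THF at −78 °C and add 10 to give the β-hydroxy ketone (aldol adduct, diastereomer mixture) F6. Dehydrate it by mesylation (MsCl, Et3N, 0 °C) and elimination with DBU at rt to give 11.

**Further compounds**
F1 | step 6 | (E)-1-[2,4-bis(benzyloxy)-6-hydroxyphenyl]-3-(dimethylamino)prop-2-en-1-one | CN(C)/C=C/C(=O)c1c(O)cc(OCc2ccccc2)cc1OCc1ccccc1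
F2 | step 6 | 5,7-bis(benzyloxy)-3-iodo-4H-chromen-4-one | O=c1c(I)coc2cc(OCc3ccccc3)cc(OCc3ccccc3)c12
F3 | step 6 | 5,7-bis(benzyloxy)-2-[4-(benzyloxy)-3-(4,4,5,5-tetramethyl-1,3,2-dioxaborolan-2-yl)phenyl]-4H-chromen-4-one | O=c1cc(-c2ccc(OCc3ccccc3)c(B3OC(C)(C)C(C)(C)O3)c2)oc2cc(OCc3ccccc3)cc(OCc3ccccc3)c12
F4 | step 6 | 5,7-bis(benzyloxy)-3-{2-(benzyloxy)-5-[5,7-bis(benzyloxy)-4-oxo-4H-chromen-2-yl]phenyl}-4H-chromen-4-one | O=c1c(-c2cc(-c3cc(=O)c4c(OCc5ccccc5)cc(OCc5ccccc5)cc4o3)ccc2OCc2ccccc2)coc2cc(OCc3ccccc3)cc(OCc3ccccc3)c12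
F5 | step 6 | 1-[2,4-bis(benzyloxy)-6-hydroxyphenyl]-2-{2-(benzyloxy)-5-[5,7-bis(benzyloxy)-4-oxo-4H-chromen-2-yl]phenyl}ethan-1-one | O=C(Cc1cc(-c2cc(=O)c3c(OCc4ccccc4)cc(OCc4ccccc4)cc3o2)ccc1OCc1ccccc1)c1c(O)cc(OCc2ccccc2)cc1OCc1ccccc1
F6 | step 7 | 1-[2,4-bis(benzyloxy)-6-(methoxymethoxy)phenyl]-2-{2-(benzyloxy)-5-[5,7-bis(benzyloxy)-4-oxo-4H-chromen-2-yl]phenyl}-3-[4-(benzyloxy)phenyl]-3-hydroxypropan-1-one (diastereomer mixture) | O=C(C(C(O)c1ccc(OCc2ccccc2)cc1)c1cc(-c2cc(=O)c3c(OCc4ccccc4)cc(OCc4ccccc4)cc3o2)ccc1OCc1ccccc1)c1c(OCOC)cc(OCc2ccccc2)cc1OCc1ccccc1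
F7 | step 8 | (2S,3R)-5,7-bis(benzyloxy)-3-{2-(benzyloxy)-5-[5,7-bis(benzyloxy)-4-oxo-4H-chromen-2-yl]phenyl}-2-[4-(benzyloxy)phenyl]chroman-4-one | O=C1c2c(OCc3ccccc3)cc(OCc3ccccc3)cc2O[C@H](c2ccc(OCc3ccccc3)cc2)[C@H]1c1cc(-c2cc(=O)c3c(OCc4ccccc4)cc(OCc4ccccc4)cc3o2)ccc1OCc1ccccc1
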